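## Retrosynthetic overview

1. End game: C11 CH2OH comes from a C4 formyl group (hydride, last step). The C10 p-coumarate and the C1 (S)-3-methylpentanoate come from two esterifications of a bicyclic lactol enal.
2. Key disconnection: dihydropyran ring B (C1–O2–C3=C4–C5–C9) comes from a cyclopentene (ring A, C5=C9) plus triformylmethane. The sequence is [2+2] photocycloaddition, strain-driven retro-aldol opening of the cyclobutane, then lactolisation. It forms C1–C9, C4–C5 and O2–C1.
3. Enabling feature: ring B is the cyclic enol-hemiacetal of a 1,5-dialdehyde (C1, C3). C1, C3, C4 and exocyclic C11 are the four carbons of HC(CHO)3, attached to the cis-vicinal pair C5/C9 of ring A. The quaternary C8 (α-OH, β-CH2O) next to C9 and the β C7–O steer face and orientation.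
4. Ring A is bought as cyclopent-2-en-1-one. C10 comes from a Morita–Baylis–Hillman reaction, C7 from a CBS reduction, C8 from an anti epoxidation, and C5=C9 from selenide opening and selenoxide elimination.
5. Ring order: ring A (purchased), then a temporary cyclobutane (made and broken in the key step), then ring B last. The extra oxidation level at C11 is removed in the final step.

Key step: step 7

Assumption: iridoid numbering is used (C1 acetal carbon, O2, C3=C4, ring-fusion C5 and C9, C6, C7, C8, C10 on C8, C11 on C4; β is the face of H5 and H9; TBS = tert-butyldimethylsilyl), and triformylmethane and (S)-3-methylpentanoic acid are taken as catalogue chemicals.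

## Route

Step 1
Reactants: 1 cyclopent-2-en-1-one; 2 formaldehyde (37% aqueous solution)
Product: 3 2-(hydroxymethyl)cyclopent-2-en-1-one
Conditions: n-Bu3P (cat.), MeOH/CHCl3, rt
Reagents that add atoms: none
Why: Morita–Baylis–Hillman reaction: reversible conjugate addition of the phosphine turns the α-carbon into an enolate that adds to formaldehyde, and loss of the phosphine restores the enone, so that C10 is placed on the future C8 without any stereochemical issue.

Step 2
Reactants: 3 2-(hydroxymethyl)cyclopent-2-en-1-one
Product: 4 2-[(tert-butyldimethylsilyloxy)methyl]cyclopent-2-en-1-one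
Conditions: TBSCl, imidazole, CH2Cl2, 0 °C to rt
Reagents that add atoms: tert-butyldimethylsilyl chloride (TBSCl), CC(C)(C)[Si](C)(C)Cl
Why: Standard silyl ether formation at the only hydroxyl group, which removes the acidic proton that would otherwise bind borane and open an uncatalysed reduction pathway in step 3.

Step 3
Reactants: 4 2-[(tert-butyldimethylsilyloxy)methyl]cyclopent-2-en-1-one
Product: 5 (1S)-2-[(tert-butyldimethylsilyloxy)methyl]cyclopent-2-en-1-ol
Conditions: (R)-2-methyl-CBS-oxazaborolidine (10 mol %), BH3·SMe2, THF, −30 °C; MeOH quench, aqueous work-up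
Reagents that add atoms: none
Why: Corey–Bakshi–Shibata reduction: the ketone should coordinate to the catalyst boron with its larger flank (the substituted alkenyl carbon) away from the B-methyl group, so that borane held on nitrogen delivers hydride to one carbonyl face in a 1,2-sense and sets C7 as S.

Step 4
Reactants: 5 (1S)-2-[(tert-butyldimethylsilyloxy)methyl]cyclopent-2-en-1-ol
Product: 6 (1S)-1-(tert-butyldimethylsilyloxy)-2-[(tert-butyldimethylsilyloxy)methyl]cyclopent-2-ene
Conditions: TBSCl, imidazole, DMF, rt
Reagents that add atoms: tert-butyldimethylsilyl chloride (TBSCl), CC(C)(C)[Si](C)(C)Cl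
Why: Standard silylation of the secondary allylic alcohol, which removes any hydroxyl-directing effect and places a bulky group on the β-face for steps 5 and 7.

Step 5
Reactants: 6 (1S)-1-(tert-butyldimethylsilyloxy)-2-[(tert-butyldimethylsilyloxy)methyl]cyclopent-2-ene
Product: 7 (1S,2S,5S)-2-(tert-butyldimethylsilyloxy)-1-[(tert-butyldimethylsilyloxy)methyl]-6-oxabicyclo[3.1.0]hexane (epoxide oxygen trans to the ring silyloxy group)
Conditions: mCPBA, CH2Cl2, 0 °C
Reagents that add atoms: 3-chloroperoxybenzoic acid (mCPBA), O=C(OO)c1cccc(Cl)c1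
Why: Prilezhaev epoxidation of the only alkene: with no free hydroxyl to direct it, the peracid should approach anti to the allylic C7 silyloxy group, which puts the epoxide oxygen (the future C8 hydroxyl) on the α-face, trans to C7–O.

Step 6
Reactants: 7 (1S,2S,5S)-2-(tert-butyldimethylsilyloxy)-1-[(tert-butyldimethylsilyloxy)methyl]-6-oxabicyclo[3.1.0]hexane
Product: 10 (1R,5S)-5-(tert-butyldimethylsilyloxy)-1-[(tert-butyldimethylsilyloxy)methyl]cyclopent-2-en-1-ol, via hydroxy selenide 8 (not isolated), via selenoxide 9 (not isolated)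
Conditions: PhSeSePh, NaBH4, EtOH, 78 °C; then 30% H2O2, THF, 0 °C to rt
Reagents that add atoms: none
Why: Organoselenium epoxide-to-allylic-alcohol transposition: the selenolate should open the epoxide by SN2 attack at the secondary C9 so that the C8–O bond and its configuration stay untouched, and the selenoxide syn-elimination can only take a hydrogen from C5 because C8 has none, which places the alkene at C5=C9.

Step 7
Reactants: 10 (1R,5S)-5-(tert-butyldimethylsilyloxy)-1-[(tert-butyldimethylsilyloxy)methyl]cyclopent-2-en-1-ol; 11 triformylmethane (methanetricarbaldehyde, reacting as its enol)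
Product: 14 (1R,4aS,6S,7R,7aS)-6-(tert-butyldimethylsilyloxy)-7-[(tert-butyldimethylsilyloxy)methyl]-1,7-dihydroxy-1,4a,5,6,7,7a-hexahydrocyclopenta[c]pyran-4-carbaldehyde, via cyclobutanol photoadduct 12 (not isolated), via open trialdehyde 13 (not isolated)
Conditions: hν (450 W medium-pressure Hg lamp, Corex filter), 11 (3 equiv, added in portions), dry MeCN, 0 °C, argon, run to partial conversion with recovery of 10
Reagents that add atoms: none
Why: Excitation of the hydrogen-bonded enol form of 11 and [2+2] photocycloaddition across C5=C9 of 10 should give the cis-fused cyclobutanol 12, whose ring strain drives spontaneous retro-aldol scission of the C1–C4 bond to trialdehyde 13, and the enolised malondialdehyde unit of 13 then adds through oxygen to the C1 aldehyde to give lactol 14 (de Mayo reaction followed by lactolisation). The closest known reaction type is the de Mayo photoannulation of cyclopentenes with methyl diformylacetate; the third formyl group here takes the part of the ester as chromophore and enol stabiliser and makes the two carbonyl groups left on C4 equivalent, so that either one closes to the same product. The temporary four-membered ring closes by stepwise [2+2] addition through a 1,4-biradical and can only be cis-fused on ring A, and ring B closes by 6-exo-trig attack of the enol oxygen on the C1 carbonyl group. C5 and C9 are set together, cis by the cyclobutane and in the absolute sense by approach to the α-face, because the β-face of 10 carries both the C8 CH2OTBS and the C7 OTBS groups while the α-face carries only the small C8 hydroxyl; C1 is set under thermodynamic control of the reversible lactol, hydroxyl exo (β) and trans to the C9–C8 bond. The step needs orientation selectivity (CHOH carbon to C9, fully substituted carbon to C5), which the quaternary C8 next to C9 secures by repelling the C(CHO)2 terminus, and chemoselectivity, which is given because 10 has no chromophore and no second alkene. Three bonds (C1–C9, C4–C5, O2–C1), three stereocentres and the C4 formyl handle for C11 should thus arise in one operation from an achiral four-carbon reagent.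

Step 8
Reactants: 14 lactol enal (as named in step 7); 15 (3S)-3-methylpentanoic acid
Product: 16 (1S,4aS,6S,7R,7aS)-6-(tert-butyldimethylsilyloxy)-7-[(tert-butyldimethylsilyloxy)methyl]-4-formyl-7-hydroxy-1,4a,5,6,7,7a-hexahydrocyclopenta[c]pyran-1-yl (3S)-3-methylpentanoate
Conditions: DCC, DMAP (cat.), CH2Cl2, −20 to 0 °C
Reagents that add atoms: none
Why: Steglich esterification of the lactol: only the C1 hydroxyl can be acylated (the C8 hydroxyl is tertiary), and since the anomers interconvert, the less hindered exo (β) hydroxyl, trans to the C9–C8 bond, should react and fix C1 as S while the side-chain stereocentre comes unchanged from 15.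

Step 9
Reactants: 16 C1 ester bis-silyl ether (as named in step 8)
Product: 17 (1S,4aS,6S,7R,7aS)-4-formyl-6,7-dihydroxy-7-(hydroxymethyl)-1,4a,5,6,7,7a-hexahydrocyclopenta[c]pyran-1-yl (3S)-3-methylpentanoate
Conditions: HF·pyridine, pyridine, THF, 0 °C to rt
Reagents that add atoms: none
Why: Fluoride-driven cleavage of both alkyl silyl ethers, in a buffered medium that should spare the C1 acyloxy acetal because the C4 formyl group withdraws the O2 lone pair and so disfavours ionisation at C1.

Step 10
Reactants: 18 (E)-p-coumaric acid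
Product: 20 (E)-3-[4-(tert-butyldimethylsilyloxy)phenyl]prop-2-enoic acid, via silyl ester silyl ether 19 (not isolated)
Conditions: TBSCl (2.2 equiv), imidazole, DMF, rt; then AcOH/THF/H2O, rt
Reagents that add atoms: tert-butyldimethylsilyl chloride (TBSCl), CC(C)(C)[Si](C)(C)Cl
Why: Exhaustive silylation followed by selective hydrolysis of the far more labile silyl ester leaves the aryl silyl ether, which masks the phenol for the carbodiimide coupling and keeps the E alkene untouched.

Step 11
Reactants: 17 triol (as named in step 9); 20 (E)-3-[4-(tert-butyldimethylsilyloxy)phenyl]prop-2-enoic acid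
Product: 21 [(1S,4aS,6S,7R,7aS)-4-formyl-6,7-dihydroxy-1-{[(3S)-3-methylpentanoyl]oxy}-1,4a,5,6,7,7a-hexahydrocyclopenta[c]pyran-7-yl]methyl (E)-3-[4-(tert-butyldimethylsilyloxy)phenyl]prop-2-enoate
Conditions: 20 (1.05 equiv), DCC, DMAP (cat.), CH2Cl2, −20 to 0 °C
Reagents that add atoms: none
Why: Steglich esterification under substrate control: the primary C10 hydroxyl should outcompete the secondary C7 and the tertiary C8 hydroxyls at low temperature with about one equivalent of acid.

Step 12
Reactants: 21 silyl-protected coumarate (as named in step 11)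
Product: 22 [(1S,4aS,6S,7R,7aS)-4-formyl-6,7-dihydroxy-1-{[(3S)-3-methylpentanoyl]oxy}-1,4a,5,6,7,7a-hexahydrocyclopenta[c]pyran-7-yl]methyl (E)-3-(4-hydroxyphenyl)prop-2-enoate
Conditions: Bu4NF, AcOH (1:1), THF, 0 °C
Reagents that add atoms: none
Why: Fluoride desilylation of an aryl silyl ether, the most fluoride-labile silyl ether class because phenoxide leaves well, with acetic acid buffering so that the ester linkages, the acyloxy acetal and the enal should survive.

Step 13
Reactants: 22 phenolic enal (as named in step 12)
Product: 23 target, [(1S,4aS,6S,7R,7aS)-6,7-dihydroxy-4-(hydroxymethyl)-1-{[(3S)-3-methylpentanoyl]oxy}-1,4a,5,6,7,7a-hexahydrocyclopenta[c]pyran-7-yl]methyl (E)-3-(4-hydroxyphenyl)prop-2-enoate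
Conditions: NaBH4, CeCl3·7H2O, MeOH/THF, −78 to −40 °C; pH 7 phosphate buffer quench
Reagents that add atoms: none
Why: Luche reduction: the cerium-modified borohydride should add in a 1,2-sense to the only aldehyde while the cinnamate, the aliphatic ester and the acyloxy acetal stay inert at low temperature, the neutral quench protects the now electron-rich enol ether, and no stereocentre is formed.

## Compound list

1 | cyclopent-2-en-1-one | O=C1CCC=C1 | starting material
2 | formaldehyde | C=O | starting material
3 | 2-(hydroxymethyl)cyclopent-2-en-1-one | OCC1=CCCC1=O | intermediate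
4 | 2-[(tert-butyldimethylsilyloxy)methyl]cyclopent-2-en-1-one | CC(C)(C)[Si](C)(C)OCC1=CCCC1=O | intermediate
5 | (1S)-2-[(tert-butyldimethylsilyloxy)methyl]cyclopent-2-en-1-ol | CC(C)(C)[Si](C)(C)OCC1=CCC[C@@H]1O | intermediate
6 | (1S)-1-(tert-butyldimethylsilyloxy)-2-[(tert-butyldimethylsilyloxy)methyl]cyclopent-2-ene | CC(C)(C)[Si](C)(C)OCC1=CCC[C@@H]1O[Si](C)(C)C(C)(C)C | intermediate
7 | (1S,2S,5S)-2-(tert-butyldimethylsilyloxy)-1-[(tert-butyldimethylsilyloxy)methyl]-6-oxabicyclo[3.1.0]hexane, epoxide α, trans to C7–OTBS | CC(C)(C)[Si](C)(C)OC[C@]12O[C@H]1CC[C@@H]2O[Si](C)(C)C(C)(C)C | intermediate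
8 | hydroxy selenide: C8 α-OH, C9 β-SePh, C7 β-OTBS, C8 β-CH2OTBS cyclopentane | CC(C)(C)[Si](C)(C)OC[C@]1(O)[C@H]([Se]c2ccccc2)CC[C@@H]1O[Si](C)(C)C(C)(C)C | intermediate (not isolated)
9 | selenoxide of 8 (configuration at selenium not defined) | CC(C)(C)[Si](C)(C)OC[C@]1(O)[C@H]([Se](=O)c2ccccc2)CC[C@@H]1O[Si](C)(C)C(C)(C)C | intermediate (not isolated)
10 | (1R,5S)-5-(tert-butyldimethylsilyloxy)-1-[(tert-butyldimethylsilyloxy)methyl]cyclopent-2-en-1-ol | CC(C)(C)[Si](C)(C)OC[C@]1(O)C=CC[C@@H]1O[Si](C)(C)C(C)(C)C | intermediate
11 | triformylmethane (methanetricarbaldehyde) | O=CC(C=O)C=O | starting material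
12 | cis-fused cyclobutanol photoadduct: 3-(TBSO)-2-[(TBSO)methyl]-2,7-dihydroxybicyclo[3.2.0]heptane-6,6-dicarbaldehyde, new bonds on the α-face, carbinol carbon not defined | O=CC1(C=O)C(O)[C@H]2[C@@H]1C[C@H](O[Si](C)(C)C(C)(C)C)[C@]2(O)CO[Si](C)(C)C(C)(C)C | intermediate (not isolated)
13 | open trialdehyde: cis-2-formylcyclopentyl malondialdehyde carrying the C7 OTBS, C8 OH and C8 CH2OTBS groups | O=C[C@H]1[C@@H](C(C=O)C=O)C[C@H](O[Si](C)(C)C(C)(C)C)[C@]1(O)CO[Si](C)(C)C(C)(C)C | intermediate (not isolated)
14 | (1R,4aS,6S,7R,7aS)-6-(TBSO)-7-[(TBSO)methyl]-1,7-dihydroxy-1,4a,5,6,7,7a-hexahydrocyclopenta[c]pyran-4-carbaldehyde | O[C@@H]1OC=C(C=O)[C@H]2C[C@H](O[Si](C)(C)C(C)(C)C)[C@](O)(CO[Si](C)(C)C(C)(C)C)[C@@H]12 | intermediate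
15 | (3S)-3-methylpentanoic acid | CC[C@H](C)CC(=O)O | starting material
16 | (1S,4aS,6S,7R,7aS)-6-(TBSO)-7-[(TBSO)methyl]-4-formyl-7-hydroxy-1,4a,5,6,7,7a-hexahydrocyclopenta[c]pyran-1-yl (3S)-3-methylpentanoate | CC[C@H](C)CC(=O)O[C@@H]1OC=C(C=O)[C@H]2C[C@H](O[Si](C)(C)C(C)(C)C)[C@](O)(CO[Si](C)(C)C(C)(C)C)[C@@H]12 | intermediate
17 | (1S,4aS,6S,7R,7aS)-4-formyl-6,7-dihydroxy-7-(hydroxymethyl)-1,4a,5,6,7,7a-hexahydrocyclopenta[c]pyran-1-yl (3S)-3-methylpentanoate | CC[C@H](C)CC(=O)O[C@@H]1OC=C(C=O)[C@H]2C[C@H](O)[C@](O)(CO)[C@@H]12 | intermediate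
18 | (E)-p-coumaric acid | O=C(O)/C=C/c1ccc(O)cc1 | starting material
19 | tert-butyldimethylsilyl (E)-3-[4-(tert-butyldimethylsilyloxy)phenyl]prop-2-enoate | CC(C)(C)[Si](C)(C)OC(=O)/C=C/c1ccc(O[Si](C)(C)C(C)(C)C)cc1 | intermediate (not isolated)
20 | (E)-3-[4-(tert-butyldimethylsilyloxy)phenyl]prop-2-enoic acid | O=C(O)/C=C/c1ccc(O[Si](C)(C)C(C)(C)C)cc1 | intermediate
21 | C10 4-O-TBS-p-coumarate of 17 | CC[C@H](C)CC(=O)O[C@@H]1OC=C(C=O)[C@H]2C[C@H](O)[C@](O)(COC(=O)/C=C/c3ccc(O[Si](C)(C)C(C)(C)C)cc3)[C@@H]12 | intermediate
22 | C10 p-coumarate of 17 (C4 formyl, free phenol) | CC[C@H](C)CC(=O)O[C@@H]1OC=C(C=O)[C@H]2C[C@H](O)[C@](O)(COC(=O)/C=C/c3ccc(O)cc3)[C@@H]12 | intermediate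
23 | CNP0241834.1 | CC[C@H](C)CC(=O)O[C@@H]1OC=C(CO)[C@H]2C[C@H](O)[C@](O)(COC(=O)/C=C/c3ccc(O)cc3)[C@@H]12 | target

## Step count and risks

Total step count: 13. Longest linear sequence: 12 (steps 1–9 and 11–13, from cyclopent-2-en-1-one).

**Step 7.**
- What may go wrong: the photoaddition may be inefficient. The strongly acidic tricarbonyl can oligomerise, the formyl-substituted enol ether chromophore of the product can undergo secondary photolysis, and the C8 hydroxyl can compete in hemiacetalisation. The orientation selectivity at the hindered C9 may also erode.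
- Fallback (sets out from 10, comes back at 14): the four-carbon partner and the redox plan are both changed. Compound 10 is irradiated with methyl diformylacetate F1, the partner whose photoannulation with cyclopentenes is established chemistry. This should give the C4 methyl ester lactol F2, whose alkoxyacrylate chromophore is known to tolerate the irradiation. Silylation of the C1 hydroxyl (Et3SiCl, imidazole) should give the triethylsilyl acetal F3. Reduction with i-Bu2AlH (CH2Cl2, −78 °C) should give the C11 allylic alcohol F4. Oxidation with MnO2 (CH2Cl2) should give the enal F5. Selective hydrolysis of the labile anomeric triethylsilyl group (AcOH/THF/H2O) then leads back to 14.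

**Step 13.**
- What may go wrong: hydride addition to the vinylogous formate may be sluggish. The free phenol may bind to borohydride. The C1 acyl group may be lost or may migrate. The C8 hydroxyl or methanol may add, under acid, to the newly electron-rich enol ether.
- Fallback (sets out from 21, comes back at 23): the order of events is changed so that hydride meets a substrate without an acidic phenol. Compound 21 is reduced (NaBH4, CeCl3·7H2O, THF-rich MeOH, low temperature) to the silyl-protected allylic alcohol F6. The last operation then becomes the buffered fluoride cleavage of the aryl silyl ether (Bu4NF/AcOH, THF, 0 °C), which gives 23.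

**Step 11.**
- What may go wrong: discrimination between the neopentyl-type primary C10 hydroxyl and the secondary C7 hydroxyl may be incomplete. DMAP may induce migration of the C1 acyl group onto the free hydroxyls.
- Fallback (sets out from 16, comes back at 22): site selection is moved from the acylation to the deprotection. Brief treatment of 16 with HF·pyridine/pyridine at 0 °C is stopped after loss of the primary silyl group. This should give the C10 mono-alcohol F7, with C7 still silylated. Steglich coupling with 20 can then occur only at C10 and should give the bis-silyl coumarate F8. One global HF·pyridine treatment removes the C7 and the phenolic silyl groups together to give 22.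

## Further compounds

F1 | step 7 | methyl diformylacetate (methyl 2-formyl-3-oxopropanoate) | COC(=O)C(C=O)C=O
F2 | step 7 | methyl (1R,4aS,6S,7R,7aS)-6-(TBSO)-7-[(TBSO)methyl]-1,7-dihydroxy-1,4a,5,6,7,7a-hexahydrocyclopenta[c]pyran-4-carboxylate | O[C@@H]1OC=C(C(=O)OC)[C@H]2C[C@H](O[Si](C)(C)C(C)(C)C)[C@](O)(CO[Si](C)(C)C(C)(C)C)[C@@H]12
F3 | step 7 | C1 β-O-triethylsilyl derivative of F2 | CC[Si](CC)(CC)O[C@@H]1OC=C(C(=O)OC)[C@H]2C[C@H](O[Si](C)(C)C(C)(C)C)[C@](O)(CO[Si](C)(C)C(C)(C)C)[C@@H]12
F4 | step 7 | C4 hydroxymethyl compound from reduction of F3 | CC[Si](CC)(CC)O[C@@H]1OC=C(CO)[C@H]2C[C@H](O[Si](C)(C)C(C)(C)C)[C@](O)(CO[Si](C)(C)C(C)(C)C)[C@@H]12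
F5 | step 7 | C4 formyl compound from oxidation of F4 (C1 β-O-triethylsilyl derivative of 14) | CC[Si](CC)(CC)O[C@@H]1OC=C(C=O)[C@H]2C[C@H](O[Si](C)(C)C(C)(C)C)[C@](O)(CO[Si](C)(C)C(C)(C)C)[C@@H]12
F6 | step 13 | 4-O-TBS ether of the target at the phenol | CC[C@H](C)CC(=O)O[C@@H]1OC=C(CO)[C@H]2C[C@H](O)[C@](O)(COC(=O)/C=C/c3ccc(O[Si](C)(C)C(C)(C)C)cc3)[C@@H]12
F7 | step 11 | C10 mono-alcohol of 16 (C7 OTBS kept) | CC[C@H](C)CC(=O)O[C@@H]1OC=C(C=O)[C@H]2C[C@H](O[Si](C)(C)C(C)(C)C)[C@](O)(CO)[C@@H]12
F8 | step 11 | C10 4-O-TBS-p-coumarate of F7 | CC[C@H](C)CC(=O)O[C@@H]1OC=C(C=O)[C@H]2C[C@H](O[Si](C)(C)C(C)(C)C)[C@](O)(COC(=O)/C=C/c3ccc(O[Si](C)(C)C(C)(C)C)cc3)[C@@H]12
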